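**Retrosynthesis (ring-forming order in the forward direction)**
1. The spiro-oxindole C3–CMe2 quaternary bond comes from an electrochemical, bromide-mediated oxidative 1,2-shift (semipinacol) of a 1,1-dimethyl-tetrahydrocarbazole. This contracts the cyclohexane ring to the cyclopentane and sets the spiro centre.
2. The indole comes from a Fischer indolization of a cis-fused tricyclic nitro-ketone with the hydrazone of 5-amino-2,2-dimethylchroman-4-one. The hydrazone is built from 2',6'-dihydroxyacetophenone.
3. The tricyclic ketone (cyclohexanone formed onto a piperidine) comes from a Diels–Alder reaction of a cyclic 3-nitro-tetrahydropyridine with a 1,1-dimethyl-2-silyloxydiene. The nitroalkene comes from L-prolinol by Wittig homologation, a nitro-Mannich/Henry cascade and dehydration.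
4. Order of ring formation: pyrrolidine (L-prolinol) → piperidine (Henry) → cyclohexanone (Diels–Alder) → indole (Fischer) → spirocyclopentane (oxidative rearrangement).

Assumption: Boc-L-prolinol, 4-methylpent-1-en-3-one and 2',6'-dihydroxyacetophenone are purchased, and diastereomers from Steps 10 and 12 are separated by chromatography.

---

**Step 1**
Reactants: 1 N-Boc-L-prolinol
Product: 2 N-Boc-L-prolinal
Conditions: Dess–Martin periodinane, NaHCO3, CH2Cl2, 0 °C → rt; use crude at once
Reagents that add atoms: none
Why: Mild oxidation of a primary alcohol to the aldehyde; the (S)-centre is the only stereocentre and is taken from L-proline.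

**Step 2**
Reactants: 2, 3 (methoxymethyl)triphenylphosphonium chloride
Product: 4 tert-butyl (2S)-2-(2-methoxyvinyl)pyrrolidine-1-carboxylate (E/Z)
Conditions: 3, KOtBu, THF, 0 °C; add 2, 0 °C → rt
Reagents that add atoms: 3, COC[P+](c1ccccc1)(c1ccccc1)c1ccccc1.[Cl-]
Why: Wittig one-carbon homologation gives the enol ether of the β-amino aldehyde, and the pyrrolidine stereocentre is untouched.

**Step 3**
Reactants: 4
Product: 5 2-[(2S)-pyrrolidin-2-yl]acetaldehyde trifluoroacetate
Conditions: TFA/H2O (9:1), 25 °C, 2 h; evaporate
Reagents that add atoms: trifluoroacetic acid (counter-ion), OC(=O)C(F)(F)F; water, O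
Why: TFA removes the Boc group and hydrolyses the enol ether in one pot, and protonation of the amine keeps the amino-aldehyde from self-condensing.

**Step 4**
Reactants: 5, 6 formaldehyde, 7 nitromethane
Product: 8 (8aS)-6-nitro-octahydroindolizin-7-ol (C6/C7 diastereomer mixture)
Conditions: 37% aq. HCHO (1.1 equiv), CH3NO2 (10 equiv), Et3N (1.1 equiv), EtOH, 0 → 25 °C, 16 h
Reagents that add atoms: formaldehyde, C=O; nitromethane, C[N+](=O)[O-]
Why: Nitro-Mannich of the free secondary amine via its CH2=N+ iminium gives N–CH2CH2NO2, and the nitronate then closes onto the tethered aldehyde by an intramolecular Henry reaction (6-exo). The C6/C7 centres are destroyed in the next step, so only C8a matters.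

**Step 5**
Reactants: 8
Product: 9 (8aS)-6-nitro-1,2,3,5,8,8a-hexahydroindolizine
Conditions: MsCl, Et3N, CH2Cl2, −20 °C → rt
Reagents that add atoms: none (the mesylate is lost in the elimination)
Why: Mesylation of the β-nitro alcohol and E1cB elimination give the conjugated cyclic trisubstituted nitroalkene (dehydrative Henry condensation).

**Step 6**
Reactants: 10 4-methylpent-1-en-3-one, 11 TBSOTf
Product: 12 tert-butyldimethyl[(4-methylpenta-1,3-dien-3-yl)oxy]silane
Conditions: TBSOTf, Et3N, CH2Cl2, 0 °C
Reagents that add atoms: TBSOTf, CC(C)(C)[Si](C)(C)OS(=O)(=O)C(F)(F)F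
Why: Soft enolization of the isopropyl side gives the 2-silyloxydiene, since the vinyl side cannot enolize (Mukaiyama-type silyl enol ether formation).

**Step 7**
Reactants: 13 2',6'-dihydroxyacetophenone, 14 acetone
Product: 15 5-hydroxy-2,2-dimethylchroman-4-one
Conditions: pyrrolidine (0.3 equiv), acetone (excess), toluene, reflux, Dean–Stark
Reagents that add atoms: acetone, CC(C)=O
Why: Kabbe condensation (enamine aldol followed by oxa-Michael) forms the 2,2-dimethylchromanone, and the two OH groups are equivalent so there is no regiochemical issue.

**Step 8**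
Reactants: 15, 16 triflic anhydride
Product: 17 2,2-dimethyl-4-oxochroman-5-yl trifluoromethanesulfonate
Conditions: Tf2O, pyridine, CH2Cl2, 0 °C
Reagents that add atoms: Tf2O, O=S(=O)(OS(=O)(=O)C(F)(F)F)C(F)(F)F
Why: Standard O-triflation of the H-bonded phenol.

**Step 9**
Reactants: 17, 18 benzophenone hydrazone
Product: 19 5-[2-(diphenylmethylene)hydrazinyl]-2,2-dimethylchroman-4-one
Conditions: Pd(OAc)2, Xantphos, Cs2CO3, toluene, 100 °C
Reagents that add atoms: benzophenone hydrazone, NN=C(c1ccccc1)c1ccccc1
Why: Pd-catalysed C–N coupling of a hydrazone with an aryl triflate; the achiral ligand installs the masked arylhydrazine at C5, ortho to the carbonyl.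

**Step 10**
Reactants: 9, 12
Product: 20 tricyclic cis-fused nitro ketone (SMILES in the list)
Conditions: 12 (3 equiv), BHT, toluene, 140 °C, sealed tube, 72 h; then 3 M HCl/THF (1:3), rt, then NaHCO3
Reagents that add atoms: none (TBS lost on hydrolysis)
Why: Proposed new method: normal-demand Diels–Alder of a basic-amine-containing cyclic trisubstituted nitroalkene with a gem-dimethyl-terminated 2-silyloxydiene. It joins the nucleophilic diene terminus CMe2 to the β-carbon of the nitroalkene and the diene CH2 to the nitro-bearing carbon. This builds the cyclohexane, the quaternary nitro carbon and the vicinal CMe2/CH array in one step; the closest known reaction is the nitroalkene/2-siloxybutadiene Diels–Alder, which can run stepwise as a Mukaiyama–Michael followed by a nitronate Michael. Suprafacial addition to the ring (Z) alkene makes the ring fusion cis and puts NO2 cis to H-c. The diene adds to the face anti to the pyrrolidine ring carbon at C8a, so the L-proline centre sets c and b. Acid hydrolysis of the silyl enol ether gives the ketone.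

**Step 11**
Reactants: 19, 20
Product: 21 indole (tetrahydrocarbazole-type)
Conditions: TsOH·H2O (4 equiv), EtOH, 85 °C, 24 h
Reagents that add atoms: none
Why: Transhydrazonation (benzophenone lost) followed by Fischer indolization. The α-quaternary CMe2 side of the ketone blocks enolization, so only the CH2 side forms the ene-hydrazine and the [3,3] shift gives a single regioisomeric 7-acyl-6-alkoxyindole; stereocentres b, c and C2' are not epimerizable.

**Step 12**
Reactants: 21
Product: 22 citrinalin B
Conditions: undivided cell, graphite(+)/Pt(−), 5 mA (~2.3 F/mol), NaBr (0.3 equiv), TFA (1.5 equiv), LiClO4, MeCN/H2O 9:1, 25 °C; then NaHCO3 work-up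
Reagents that add atoms: water, O
Why: Anodically generated Br+ brominates indole C3, and water adds at C2 to give the 3-bromo-2-hydroxyindoline. An anti-periplanar semipinacol 1,2-shift of CMe2 from C2 to C3 then forms the spiro quaternary bond and contracts the ring to the cyclopentane, with a net H2O → O transfer and H2 at the cathode. The amine is protonated and so protected from oxidation. Bromination is expected from the convex face, opposite the cis-fused piperidine ring, so the shift delivers CMe2 to the concave face and leaves the aryl cis to the piperidine CH2 groups, as in the target.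

---

**Compound list**

| No. | Name | SMILES | Role |
|---|---|---|---|
| 1 | N-Boc-L-prolinol | CC(C)(C)OC(=O)N1CCC[C@H]1CO | starting material |
| 2 | N-Boc-L-prolinal | CC(C)(C)OC(=O)N1CCC[C@H]1C=O | intermediate |
| 3 | (methoxymethyl)triphenylphosphonium chloride | COC[P+](c1ccccc1)(c1ccccc1)c1ccccc1.[Cl-] | starting material |
| 4 | Boc-2-(2-methoxyvinyl)pyrrolidine | CC(C)(C)OC(=O)N1CCC[C@H]1C=COC | intermediate |
| 5 | 2-[(2S)-pyrrolidin-2-yl]acetaldehyde TFA salt | O=CC[C@@H]1CCC[NH2+]1.[O-]C(=O)C(F)(F)F | intermediate |
| 6 | formaldehyde | C=O | starting material |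
| 7 | nitromethane | C[N+](=O)[O-] | starting material |
| 8 | 6-nitro-octahydroindolizin-7-ol | OC1C[C@@H]2CCCN2CC1[N+](=O)[O-] | intermediate |
| 9 | 6-nitro-hexahydroindolizine (nitroalkene) | [O-][N+](=O)C1=CC[C@@H]2CCCN2C1 | intermediate |
| 10 | 4-methylpent-1-en-3-one | C=CC(=O)C(C)C | starting material |
| 11 | TBSOTf | CC(C)(C)[Si](C)(C)OS(=O)(=O)C(F)(F)F | starting material |
| 12 | 3-TBSO-4-methylpenta-1,3-diene | C=CC(O[Si](C)(C)C(C)(C)C)=C(C)C | intermediate |
| 13 | 2',6'-dihydroxyacetophenone | CC(=O)c1c(O)cccc1O | starting material |
| 14 | acetone | CC(C)=O | starting material |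
| 15 | 5-hydroxy-2,2-dimethylchroman-4-one | CC1(C)CC(=O)c2c(O)cccc2O1 | intermediate |
| 16 | triflic anhydride | O=S(=O)(OS(=O)(=O)C(F)(F)F)C(F)(F)F | starting material |
| 17 | chromanone 5-triflate | CC1(C)CC(=O)c2c(OS(=O)(=O)C(F)(F)F)cccc2O1 | intermediate |
| 18 | benzophenone hydrazone | NN=C(c1ccccc1)c1ccccc1 | starting material |
| 19 | N-aryl benzophenone hydrazone | CC1(C)CC(=O)c2c(NN=C(c3ccccc3)c3ccccc3)cccc2O1 | intermediate |
| 20 | cis-fused tricyclic nitro ketone (2,2-dimethylcyclohexanone fused to the indolizidine, nitro at the ring-fusion carbon) | O=C1CC[C@]2([N+](=O)[O-])CN3CCC[C@H]3C[C@@H]2C1(C)C | intermediate |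
| 21 | indole | CC1(C)CC(=O)c2c(ccc3c2[nH]c4c3C[C@]5([N+](=O)[O-])CN6CCC[C@H]6C[C@@H]5C4(C)C)O1 | intermediate |
| 22 | citrinalin B | CC1(C)CC(=O)c2c(ccc3c2NC(=O)[C@]32C[C@]3([N+](=O)[O-])CN4CCC[C@H]4C[C@@H]3C2(C)C)O1 | target |

**Total steps:** 12. **Longest linear sequence:** 8 (Steps 1, 2, 3, 4, 5, 10, 11, 12, from Boc-L-prolinol).

**Three steps most likely to fail**
1. **Step 10 (proposed new Diels–Alder).** The Z-methyl on the diene terminus and the hindered trisubstituted nitroalkene may stall the cycloaddition, or the facial selectivity may be low.
   Fallback (known chemistry): run it stepwise. First a Lewis-acid Mukaiyama–Michael of 12 onto 9 (TMSOTf, CH2Cl2) to give the open-chain vinyl ketone and nitronate, then DBU-mediated intramolecular 6-endo nitro-Michael closure to 20.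
2. **Step 12 (electrochemical rearrangement).** Aryl bromination, amine oxidation or the wrong face of migration could compete.
   Fallback: switch the oxidant manifold to singlet oxygen. Rose Bengal, O2 and visible light give the 3-hydroperoxyindolenine, which is reduced with PPh3 and rearranged with TsOH to the spirooxindole.
3. **Step 11 (Fischer on a hindered ketone with an ortho-acyl aryl hydrazine).** Slow transhydrazonation, or indazole formation from the ortho ketone, may occur.
   Fallback: use a different aryl disconnection. Run the Fischer with 3-benzyloxyphenylhydrazone, carry it through the oxidative rearrangement, then build the chromanone by ortho-acylation and cyclization with 3-methylbut-2-enoic acid (Eaton's reagent) after debenzylation.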